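**Strategy**

The cyclohexenedione ring (C1 and C3 carbonyls, C2 gem-diprenyl, C4 acyl-bearing, C5 enol, C6 carbinol) is cut at C2–C3 and C4–C5. An acyclic ketoester holding C5–C6–C1–C2, with the C6 stereocentre already set by catalytic asymmetric enolate hydroxylation, meets an ethoxy-ynone that brings C3, C4 and the isobutyryl group. Conjugate addition makes the C2–C3 bond at the quaternary carbon, and the allenolate formed closes C4–C5 by Claisen condensation in the same flask; acid then unveils the triketone. The step exploits the quaternary C6: it leaves the C2 hydrogen as the only enolisable site and makes the C5 ester non-enolisable, so one enolate and one ring closure are possible.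

Key step: step 5

Assumption: the (R,R)-configured titanium TADDOLate catalyst is taken to give the (2S)-alcohol 7; if the sense of induction on this substrate proves opposite, the (S,S)-ligand is used with nothing else changed.

**Route**

Step 1
Reactants: 1 methyl acetoacetate; 2 prenyl bromide (1-bromo-3-methylbut-2-ene)
Product: 5 methyl 7-methyl-2,4-bis(3-methylbut-2-en-1-yl)-3-oxooct-6-enoate (racemic at C2), via monoprenyl enolate 3 (not isolated), via diprenyl enolate 4 (not isolated)
Conditions: LiN(iPr)2 (2.1 equiv), THF, 0 °C; 2 (1.0 equiv); LiN(iPr)2 (1.05 equiv), −78 → 0 °C; 2 (1.05 equiv); then 2 (1.3 equiv), DMPU, 0 → 45 °C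
Reagents that add atoms: prenyl bromide (2), CC(C)=CCBr
Why: Iterative Weiler dianion alkylation should deliver both prenyl groups to the γ-carbon, because each dianion reacts only at its more basic terminal carbanion, after which the remaining β-ketoester enolate is C-alkylated at the α-carbon by the third portion of bromide; the α-stereocentre formed is racemic and is planarised again in step 2.

Step 2
Reactants: 5 methyl 7-methyl-2,4-bis(3-methylbut-2-en-1-yl)-3-oxooct-6-enoate; 6 racemic 3-phenyl-2-(phenylsulfonyl)oxaziridine
Product: 7 methyl (2S)-2-hydroxy-7-methyl-2,4-bis(3-methylbut-2-en-1-yl)-3-oxooct-6-enoate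
Conditions: 6 (1.2 equiv), TiCl2(MeCN)2(L) (5 mol %), L = (4R,5R)-2,2-dimethyl-α,α,α′,α′-tetra(1-naphthyl)-1,3-dioxolane-4,5-dimethanolate, CH2Cl2, rt
Reagents that add atoms: 3-phenyl-2-(phenylsulfonyl)oxaziridine (6), O=S(=O)(c1ccccc1)N1OC1c1ccccc1
Why: Catalytic enantioselective electrophilic α-hydroxylation of a β-ketoester: the chelated titanium enolate is oxidised by the N-sulfonyloxaziridine on the face left open by the TADDOL aryl groups, which should set the carbinol centre as (S), while the trisubstituted alkenes are inert to the oxaziridine at room temperature.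

Step 3
Reactants: 7 methyl (2S)-2-hydroxy-7-methyl-2,4-bis(3-methylbut-2-en-1-yl)-3-oxooct-6-enoate; 8 N-(trimethylsilyl)imidazole
Product: 9 methyl (2S)-7-methyl-2,4-bis(3-methylbut-2-en-1-yl)-3-oxo-2-[(trimethylsilyl)oxy]oct-6-enoate
Conditions: 8 (2 equiv), CH2Cl2, rt
Reagents that add atoms: N-(trimethylsilyl)imidazole (8), C[Si](C)(C)n1ccnc1
Why: Silylation of the tertiary alcohol with a neutral, strongly silylating reagent masks the hydroxyl group, so that in step 5 no alkoxide can add to the ynone or start an α-ketol shift, and it leaves the quaternary stereocentre untouched.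

Step 4
Reactants: 10 ethoxyacetylene; 11 N-methoxy-N-methylisobutyramide
Product: 13 1-ethoxy-4-methylpent-1-yn-3-one, via lithium ethoxyacetylide 12 (not isolated)
Conditions: n-BuLi (1.0 equiv), THF, −78 °C; 11 (1.0 equiv), −78 → −20 °C; AcOH (1.0 equiv), −78 °C; filtration through neutral alumina
Reagents that add atoms: none
Why: Weinreb ketone synthesis: the lithium acetylide adds once to the N-methoxy-N-methylamide and the chelated tetrahedral adduct collapses only on protonation, which should give the push–pull ynone without over-addition.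

Step 5
Reactants: 9 methyl (2S)-7-methyl-2,4-bis(3-methylbut-2-en-1-yl)-3-oxo-2-[(trimethylsilyl)oxy]oct-6-enoate; 13 1-ethoxy-4-methylpent-1-yn-3-one
Product: 17 (6R)-5,6-dihydroxy-2,2,6-tris(3-methylbut-2-en-1-yl)-4-(2-methylpropanoyl)cyclohex-4-ene-1,3-dione (the target), via lithium enolate 14 (not isolated), via lithium allenolate 15 (not isolated), via ethoxy enone silyl ether 16 (not isolated)
Conditions: LiN(iPr)2 (1.1 equiv), THF, −78 → −40 °C; 13 (1.2 equiv), −78 → −20 °C; then 1 M aq HCl, THF, −78 °C → rt
Reagents that add atoms: water, O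
Why: Proposed new method: LiN(iPr)2 removes the only enolisable hydrogen of 9 (on the diprenylated carbon, the future C2), and the tetrasubstituted enolate 14 adds in conjugate fashion to the ethoxy-bearing alkyne carbon of the push–pull ynone 13 (future C3); this forms the C2–C3 bond and an allenolate 15, whose central carbon (future C4) attacks the non-enolisable methyl ester (future C5) and expels methoxide to close the carbocycle as the vinylogous ethyl ester 16. The closest known reaction type is the Michael–Claisen annulation of a carbanion, a conjugate acceptor and an ester; the alkoxy-ynone serves here as an acylketene equivalent that should meet a hindered enolate at carbon. The ring closes in the 6-(enolexo)-exo-trig mode, helped by the quaternary carbons C2 and C6 in the chain. No stereocentre is formed, and the C6 carbinol centre, which is quaternary and has no acidic hydrogen, passes through unchanged. The step needs conjugate instead of carbonyl addition, secured by the isopropyl group beside the ynone carbonyl and the polarisation by the ethoxy group, and closure onto the ester, since attack on the C1 ketone would give a four-membered ring. Dilute acid in the same flask then hydrolyses the vinylogous ester at C3 and the silyl ether to 17.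

**Compound list**

1 | methyl acetoacetate | CC(=O)CC(=O)OC | starting material
2 | prenyl bromide (1-bromo-3-methylbut-2-ene) | CC(C)=CCBr | starting material
3 | lithium enolate of methyl 7-methyl-3-oxooct-6-enoate | CC(C)=CCCC(=O)C=C([O-])OC.[Li+] | intermediate
4 | lithium enolate of methyl 7-methyl-4-(3-methylbut-2-en-1-yl)-3-oxooct-6-enoate | CC(C)=CCC(CC=C(C)C)C(=O)C=C([O-])OC.[Li+] | intermediate
5 | methyl 7-methyl-2,4-bis(3-methylbut-2-en-1-yl)-3-oxooct-6-enoate (racemic) | COC(=O)C(CC=C(C)C)C(=O)C(CC=C(C)C)CC=C(C)C | intermediate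
6 | racemic 3-phenyl-2-(phenylsulfonyl)oxaziridine | O=S(=O)(c1ccccc1)N1OC1c1ccccc1 | starting material
7 | methyl (2S)-2-hydroxy-7-methyl-2,4-bis(3-methylbut-2-en-1-yl)-3-oxooct-6-enoate | COC(=O)[C@](O)(CC=C(C)C)C(=O)C(CC=C(C)C)CC=C(C)C | intermediate
8 | N-(trimethylsilyl)imidazole | C[Si](C)(C)n1ccnc1 | starting material
9 | methyl (2S)-7-methyl-2,4-bis(3-methylbut-2-en-1-yl)-3-oxo-2-[(trimethylsilyl)oxy]oct-6-enoate | COC(=O)[C@](O[Si](C)(C)C)(CC=C(C)C)C(=O)C(CC=C(C)C)CC=C(C)C | intermediate
10 | ethoxyacetylene | CCOC#C | starting material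
11 | N-methoxy-N-methylisobutyramide | CC(C)C(=O)N(C)OC | starting material
12 | lithium ethoxyacetylide | CCOC#[C-].[Li+] | intermediate
13 | 1-ethoxy-4-methylpent-1-yn-3-one | CCOC#CC(=O)C(C)C | intermediate
14 | lithium enolate of 9 (enolate carbon is the diprenylated carbon) | COC(=O)[C@](O[Si](C)(C)C)(CC=C(C)C)C([O-])=C(CC=C(C)C)CC=C(C)C.[Li+] | intermediate
15 | lithium allenolate, the conjugate adduct of 14 to 13 | COC(=O)[C@](O[Si](C)(C)C)(CC=C(C)C)C(=O)C(CC=C(C)C)(CC=C(C)C)C(OCC)=C=C([O-])C(C)C.[Li+] | intermediate
16 | (6S)-3-ethoxy-2-(2-methylpropanoyl)-4,4,6-tris(3-methylbut-2-en-1-yl)-6-[(trimethylsilyl)oxy]cyclohex-2-ene-1,5-dione | CC(C)=CCC1(CC=C(C)C)C(OCC)=C(C(=O)C(C)C)C(=O)[C@](O[Si](C)(C)C)(CC=C(C)C)C1=O | intermediate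
17 | (6R)-5,6-dihydroxy-2,2,6-tris(3-methylbut-2-en-1-yl)-4-(2-methylpropanoyl)cyclohex-4-ene-1,3-dione | CC(C)=CCC1(CC=C(C)C)C(=O)C(C(=O)C(C)C)=C(O)[C@](O)(CC=C(C)C)C1=O | target

**Count and risks**

Total step count: 5. Longest linear sequence: 4 steps (steps 1, 2, 3 and 5); step 4 is a one-step side branch.

Steps most likely to fail:

1. Step 5 (proposed new method). The conjugate addition may be too slow at the congested enolate carbon. Attack through the enolate oxygen, proton transfer from the isobutyryl α-position of the ynone, or migration of the silyl group to the enolate oxygen could then take over. The liberated methoxide may also open the non-enolisable product before the quench. The fallback uses known chemistry, sets out from 9 and comes back at 17. The lithium enolate of 9 is transmetalated with MgBr2·OEt2 and C-acetylated with acetyl chloride to methyl (2S)-4-acetyl-7-methyl-2,4-bis(3-methylbut-2-en-1-yl)-3-oxo-2-[(trimethylsilyl)oxy]oct-6-enoate F1. LiN(iPr)2 at −78 °C then forms the kinetic methyl ketone enolate, which closes onto the ester by intramolecular Claisen condensation to (6R)-2,2,6-tris(3-methylbut-2-en-1-yl)-6-[(trimethylsilyl)oxy]cyclohexane-1,3,5-trione F2. Acylation of this trione at C4, between the C3 and C5 carbonyls, with isobutyric acid, DCC and DMAP (O-acylation, then O-to-C acyl shift) should give (6R)-5-hydroxy-2,2,6-tris(3-methylbut-2-en-1-yl)-4-(2-methylpropanoyl)-6-[(trimethylsilyl)oxy]cyclohex-4-ene-1,3-dione F3. Dilute aqueous HCl in THF then removes the silyl group to give 17.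

2. Step 2. Facial discrimination may be poor on an acyclic β-ketoester with a small ester group and a branched ketone side, and turnover may be slow at the hindered titanium enolate. The fallback sets out from 5 and comes back at 7. Compound 5 is hydroxylated without a chiral catalyst (KN(SiMe3)2, THF, −78 °C; then 6) to racemic methyl 2-hydroxy-7-methyl-2,4-bis(3-methylbut-2-en-1-yl)-3-oxooct-6-enoate F4. Its enantiomers are separated by preparative chromatography on a chiral stationary phase; the (2S)-enantiomer is 7 and methyl (2R)-2-hydroxy-7-methyl-2,4-bis(3-methylbut-2-en-1-yl)-3-oxooct-6-enoate F5 is set aside.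

3. Step 1. Regeneration of the dianion before the second alkylation may be incomplete, and bromide may react early at the α-carbon, giving mixtures of regioisomers that are hard to separate. The fallback sets out from 1 and comes back at 5. Compound 1 is first alkylated at the α-carbon with 2 (K2CO3, acetone, reflux) to methyl 2-acetyl-5-methylhex-4-enoate F6, which is isolated. Its dianion (NaH, then n-BuLi, THF, 0 °C) is prenylated at the γ-carbon to methyl 7-methyl-2-(3-methylbut-2-en-1-yl)-3-oxooct-6-enoate F7, which is purified. A second dianion formation and prenylation then gives 5.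

Further compounds
F1 | step 5 | methyl (2S)-4-acetyl-7-methyl-2,4-bis(3-methylbut-2-en-1-yl)-3-oxo-2-[(trimethylsilyl)oxy]oct-6-enoate | COC(=O)[C@](O[Si](C)(C)C)(CC=C(C)C)C(=O)C(CC=C(C)C)(CC=C(C)C)C(C)=O
F2 | step 5 | (6R)-2,2,6-tris(3-methylbut-2-en-1-yl)-6-[(trimethylsilyl)oxy]cyclohexane-1,3,5-trione | CC(C)=CCC1(CC=C(C)C)C(=O)CC(=O)[C@](O[Si](C)(C)C)(CC=C(C)C)C1=O
F3 | step 5 | (6R)-5-hydroxy-2,2,6-tris(3-methylbut-2-en-1-yl)-4-(2-methylpropanoyl)-6-[(trimethylsilyl)oxy]cyclohex-4-ene-1,3-dione | CC(C)=CCC1(CC=C(C)C)C(=O)C(C(=O)C(C)C)=C(O)[C@](O[Si](C)(C)C)(CC=C(C)C)C1=O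
F4 | step 2 | racemic methyl 2-hydroxy-7-methyl-2,4-bis(3-methylbut-2-en-1-yl)-3-oxooct-6-enoate | COC(=O)C(O)(CC=C(C)C)C(=O)C(CC=C(C)C)CC=C(C)C
F5 | step 2 | methyl (2R)-2-hydroxy-7-methyl-2,4-bis(3-methylbut-2-en-1-yl)-3-oxooct-6-enoate | COC(=O)[C@@](O)(CC=C(C)C)C(=O)C(CC=C(C)C)CC=C(C)C
F6 | step 1 | methyl 2-acetyl-5-methylhex-4-enoate | CC(=O)C(CC=C(C)C)C(=O)OC
F7 | step 1 | methyl 7-methyl-2-(3-methylbut-2-en-1-yl)-3-oxooct-6-enoate | COC(=O)C(CC=C(C)C)C(=O)CCC=C(C)C
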